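**Strategy.** The cage is unlocked at the cyclopropane bond Ci–Cj, which reveals a norbornene whose two adjacent quaternary ring-fusion carbons, Ca and Cf, are shared with the cyclohexane ring Ca–Cb–Cc–Cd–Ce–Cf. A single catalytic asymmetric intramolecular Diels–Alder reaction exploits exactly this Ca–Cf junction: it forms Ca–Cf and Ci–Ch, closes the cyclohexene and the bicyclo[2.2.1]heptene, and sets Ca, Cf, Ch and Ci, leaving an exo bromide on Ci and a silyl enol ether at Ck/Cj ready to close Ci–Cj. The substrate is a 2-silyloxy-3-methylcyclopentadiene whose C1 carries a CMe2–(Z)-CH=CH–CH2 tether ending in a (Z)-3-bromo-2-alkylacrolein.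

Key step: step 13

**Remarks on the chemistry**

- Labels: Ca = quaternary carbon bearing CH2OAc; Cb (CH2), Cc (CHOH), Cd (CHOAc), Ce (CMe2) = the other cyclohexane carbons; Cf = quaternary cage apex bonded to Ca and Ce; Cg = cage CH2; Ch, Ci, Cj = cyclopropane carbons (Ch next to Cg, Ci next to Ca, Cj methyl-bearing); Ck = cage CHOAc.
- Structures: the (Z,Z) cycloaddition substrate 17 and the adduct 18 were checked atom by atom against the target and stand as drawn. CHO and Br are cis on Ca=Ci, both end up on the Cg side, and Ci inverts on cyclopropane closure. No structure needed correcting.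
- Vinyl bromide geometry: bromination–dehydrobromination of a 2-substituted acrylate or acrolein places bromine trans to the carbonyl group, and Br2 would also attack the tether alkene. The vinyl bromide is therefore made first on a small acrylate whose ester carbon later becomes Cb, which puts Br cis to the carbon that becomes the formyl group.
- Assumption: the (S)-catalyst is taken to expose the enal face that leads to 18, as it does for 2-substituted acroleins with cyclopentadiene. If the sense proved opposite, the (R)-catalyst would be used with no other change.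

**Route**

Step 1
Reactants: 1 2-methylcyclopent-2-en-1-one
Product: 2 tert-butyl(dimethyl)[(5-methylcyclopenta-1,4-dien-1-yl)oxy]silane
Conditions: TBSOTf, Et3N, CH2Cl2, 0 °C
Reagents that add atoms: tert-butyldimethylsilyl triflate, CC(C)(C)[Si](C)(C)OS(=O)(=O)C(F)(F)F
Why: Soft enolisation of the enone at the α′-carbon gives the cross-conjugated 2-silyloxydiene, the usual kinetic outcome for cyclopentenones; no stereocentre is formed.

Step 2
Reactants: 3 2-methylbut-3-yn-2-ol
Product: 4 hexacarbonyl[μ-(2-methylbut-3-yn-2-ol)]dicobalt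
Conditions: Co2(CO)8, CH2Cl2, 23 °C
Reagents that add atoms: dicobalt octacarbonyl, O=C=[Co](=C=O)(=C=O)(=C=O)[Co](=C=O)(=C=O)(=C=O)=C=O
Why: A terminal alkyne displaces two CO ligands of Co2(CO)8 to give the stable μ-alkyne complex required for the Nicholas reaction.

Step 3
Reactants: 4 hexacarbonyl[μ-(2-methylbut-3-yn-2-ol)]dicobalt; 2 tert-butyl(dimethyl)[(5-methylcyclopenta-1,4-dien-1-yl)oxy]silane
Product: 6 2-methyl-5-(2-methylbut-3-yn-2-yl)cyclopent-2-en-1-one (racemic), via alkylated hexacarbonyldicobalt complex 5 (not isolated)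
Conditions: BF3·OEt2, CH2Cl2, −78 °C; then (NH4)2Ce(NO3)6, acetone, 0 °C
Reagents that add atoms: none
Why: Nicholas reaction: BF3 ionises the tertiary propargylic alcohol to the cobalt-stabilised cation, the enol-ether carbon of 2 captures it to join Ce to Cf without allenyl by-products, and Ce(IV) then frees the alkyne; the ring stereocentre is racemic and is erased in step 12.

Step 4
Reactants: 7 ethyl 2-(hydroxymethyl)prop-2-enoate
Product: 8 ethyl 2-({[tert-butyl(dimethyl)silyl]oxy}methyl)prop-2-enoate
Conditions: TBSCl, imidazole, CH2Cl2, 0 → 23 °C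
Reagents that add atoms: tert-butyldimethylsilyl chloride, CC(C)(C)[Si](C)(C)Cl
Why: Standard silylation of a primary alcohol, which keeps the oxygen-bearing carbon distinct from the ester carbon and prevents epoxide formation in step 5.

Step 5
Reactants: 8 ethyl 2-({[tert-butyl(dimethyl)silyl]oxy}methyl)prop-2-enoate
Product: 10 ethyl (E)-3-bromo-2-({[tert-butyl(dimethyl)silyl]oxy}methyl)prop-2-enoate, via dibromide 9 (not isolated)
Conditions: Br2, CH2Cl2, 0 °C; then DBU, 0 → 23 °C
Reagents that add atoms: bromine, BrBr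
Why: Bromination–dehydrobromination: anti addition of Br2 and E2 loss of HBr from the more acidic CH2Br side should give the β-bromoacrylate with Br trans to the ester, as in the 2-methylacrylate and methacrolein series, which puts Br cis to the silyloxymethyl carbon (geometry to be confirmed by NOE on 11).

Step 6
Reactants: 10 ethyl (E)-3-bromo-2-({[tert-butyl(dimethyl)silyl]oxy}methyl)prop-2-enoate
Product: 11 (Z)-3-bromo-2-({[tert-butyl(dimethyl)silyl]oxy}methyl)prop-2-en-1-ol
Conditions: DIBAL-H, CH2Cl2, −78 °C; Rochelle salt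
Reagents that add atoms: none
Why: DIBAL 1,2-reduction of an enoate to the allylic alcohol leaves the vinyl bromide and its geometry untouched.

Step 7
Reactants: 11 (Z)-3-bromo-2-({[tert-butyl(dimethyl)silyl]oxy}methyl)prop-2-en-1-ol
Product: 12 (E)-{[3-bromo-2-(bromomethyl)prop-2-en-1-yl]oxy}(tert-butyl)dimethylsilane
Conditions: CBr4, PPh3, CH2Cl2, 0 °C
Reagents that add atoms: carbon tetrabromide, BrC(Br)(Br)Br
Why: The Appel reaction converts the primary allylic alcohol to the bromide under neutral conditions tolerated by the silyl ether and the vinyl bromide.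

Step 8
Reactants: 6 2-methyl-5-(2-methylbut-3-yn-2-yl)cyclopent-2-en-1-one; 12 (E)-{[3-bromo-2-(bromomethyl)prop-2-en-1-yl]oxy}(tert-butyl)dimethylsilane
Product: 13 5-[(6Z)-7-bromo-6-({[tert-butyl(dimethyl)silyl]oxy}methyl)-2-methylhept-6-en-3-yn-2-yl]-2-methylcyclopent-2-en-1-one
Conditions: CuI, K2CO3, DMF, 23 °C
Reagents that add atoms: none
Why: Copper-mediated alkynyl–allyl coupling substitutes the primary allylic bromide at CH2 and forms the Cb–Cc bond of a skipped enyne, while the vinylic bromide is inert under these conditions.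

Step 9
Reactants: 13 skipped enyne ketone
Product: 14 5-[(3Z,6Z)-7-bromo-6-({[tert-butyl(dimethyl)silyl]oxy}methyl)-2-methylhepta-3,6-dien-2-yl]-2-methylcyclopent-2-en-1-one
Conditions: H2 (1 atm), Lindlar catalyst, quinoline, EtOAc, 23 °C, uptake monitored
Reagents that add atoms: none
Why: Lindlar semihydrogenation delivers H2 syn and stops at the (Z)-alkene Cc=Cd; the poisoned catalyst should spare the trisubstituted enone and the vinyl bromide.

Step 10
Reactants: 14 (3Z,6Z)-dienyl silyl ether ketone
Product: 15 5-[(3Z,6Z)-7-bromo-6-(hydroxymethyl)-2-methylhepta-3,6-dien-2-yl]-2-methylcyclopent-2-en-1-one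
Conditions: HF·pyridine, pyridine, THF, 0 → 23 °C
Reagents that add atoms: none
Why: Buffered fluoride cleaves the primary TBS ether without the basic conditions that could isomerise the vinyl bromide.

Step 11
Reactants: 15 (3Z,6Z)-dienyl allylic alcohol ketone
Product: 16 (2Z,4Z)-2-(bromomethylidene)-6-methyl-6-(3-methyl-2-oxocyclopent-3-en-1-yl)hept-4-enal
Conditions: MnO2, CH2Cl2, 23 °C
Reagents that add atoms: none
Why: MnO2 oxidises the allylic alcohol to the enal under neutral heterogeneous conditions that preserve the Z geometry (Br cis to CHO) and the other alkenes.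

Step 12
Reactants: 16 keto bromoenal
Product: 17 (2Z,4Z)-2-(bromomethylidene)-6-{2-[tert-butyl(dimethyl)silyl]oxy-3-methylcyclopenta-1,3-dien-1-yl}-6-methylhept-4-enal
Conditions: TBSOTf, i-Pr2NEt, CH2Cl2, −78 → −40 °C; cold pentane/NaHCO3 work-up, used at once
Reagents that add atoms: tert-butyldimethylsilyl triflate, CC(C)(C)[Si](C)(C)OS(=O)(=O)C(F)(F)F
Why: Soft enolisation with a hindered amine removes the α′ proton on Cf and gives directly the cyclopentadiene isomer with the tether on a diene terminus, the non-enolisable enal being left alone at low temperature; the racemic ring stereocentre disappears.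

Step 13
Reactants: 17 (Z,Z)-bromoenal tethered to the silyloxycyclopentadiene
Product: 18 exo-formyl exo-bromo norbornene silyl enol ether (CHO on Ca and Br on Ci both on the Cg side; cyclohexene fused at Ca–Cf with Cb on the Ck side)
Conditions: (S)-3,3-diphenyl-1-(2-methylphenyl)tetrahydro-1H,3H-pyrrolo[1,2-c][1,3,2]oxazaborole (20 mol %), HNTf2 (17 mol %), CH2Cl2, −78 °C; Et3N quench
Reagents that add atoms: none
Why: The N-protonated oxazaborolidine binds the formyl oxygen and lowers the enal LUMO, and the tethered cyclopentadiene adds across Ca=Ci in a concerted, asynchronous [4+2] in which Ci–Ch bonding should lead, because the tether forces the silyloxy-activated terminus Cf onto the α-carbon Ca. The closest known reaction types are the exo-formyl-selective oxazaborolidinium-catalysed Diels–Alder reaction of 2-substituted acroleins with cyclopentadiene and the type 1 intramolecular Diels–Alder reaction of 1-alkenylcyclopentadienes. The cyclohexene Ca–Cb–Cc–Cd–Ce–Cf closes as the tether ring in the fused mode through Ca–Cf, and the bicyclo[2.2.1]heptene closes as the cycloadduct ring through Ci–Ch, suprafacially on both partners. Ca and Ci are related by retention of the Z geometry (CHO and Br cis), their orientation to the bridge comes from the exo-formyl transition state that keeps the α-branch Cb under the diene and CHO and Br toward Cg, Cf and Ch follow from suprafacial addition to the diene, and the absolute sense of all four comes from the catalyst shielding one enal face. The step needs fused regiochemistry, which the four-atom Z-alkene tether enforces, exo-formyl selectivity, which the α-branch and the catalyst favour, and survival of the silyl dienol ether, which the slight deficit of HNTf2, −78 °C and the amine quench protect.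

Step 14
Reactants: 18 exo-formyl exo-bromo norbornene silyl enol ether
Product: 20 tricyclene keto aldehyde (cyclopropane Ch–Ci–Cj closed; Ck ketone; Ca–CHO; Cc=Cd), via caesium enolate 19 (not isolated)
Conditions: CsF, DMF, 0 → 23 °C
Reagents that add atoms: none
Why: Fluoride unmasks the Ck/Cj enolate, whose carbon Cj displaces the exo bromide on Ci from the endo side in a 3-exo-tet intramolecular alkylation (the known route from 5-exo-substituted norbornan-2-ones to nortricyclanones), with inversion at Ci and Cj fixed by the cage.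

Step 15
Reactants: 20 tricyclene keto aldehyde
Product: 21 diol (Ca–CH2OH; Ck–OH pointing to the Cg side)
Conditions: Al(Oi-Pr)3, i-PrOH, toluene, 90 °C, prolonged
Reagents that add atoms: none
Why: Meerwein–Ponndorf–Verley reduction: the aldehyde is reduced essentially irreversibly and the hindered ketone reversibly, so Ck should settle as the more stable carbinol with OH toward Cg and away from the 1,3-related Cb, by a two-electron hydride transfer that cannot open the cyclopropyl ketone as a ketyl would.

Step 16
Reactants: 21 diol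
Product: 23 tetraol (cis-diol at Cc/Cd on the face of Ca–CH2OH), via osmate(VI) ester TMEDA chelate 22 (not isolated)
Conditions: OsO4 (1.05 equiv), TMEDA, CH2Cl2, −78 → −20 °C; then aq. Na2SO3, THF, reflux
Reagents that add atoms: osmium tetroxide, O=[Os](=O)(=O)=O
Why: Hydrogen-bond-directed osmylation: the axial Ca–CH2OH, 1,3-diaxial to Cc, binds the OsO4·TMEDA complex and steers the suprafacial [3+2] addition to its own face of Cc=Cd, giving the cis-diol syn to CH2OH, and sulfite cleaves the osmate ester without acid.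

Step 17
Reactants: 23 tetraol
Product: 24 CNP0111873.1 (CH2OAc on Ca; OAc on Cd and Ck; free axial OH on Cc)
Conditions: Ac2O, pyridine, DMAP (cat.), CH2Cl2, 0 → 23 °C, stopped at the triacetate
Reagents that add atoms: acetic anhydride, CC(=O)OC(C)=O
Why: DMAP-catalysed acetylation should esterify the primary, the equatorial Cd and the cage Ck hydroxyls, whereas the axial Cc hydroxyl, syn-axial to both Ca–CH2OAc and a Ce methyl, reacts far more slowly and is left free.

**Compound list**

1 | 2-methylcyclopent-2-en-1-one | CC1=CCCC1=O | starting material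
2 | tert-butyl(dimethyl)[(5-methylcyclopenta-1,4-dien-1-yl)oxy]silane | CC1=CCC=C1O[Si](C)(C)C(C)(C)C | intermediate
3 | 2-methylbut-3-yn-2-ol | CC(C)(O)C#C | starting material
4 | hexacarbonyl[μ-(2-methylbut-3-yn-2-ol)]dicobalt | CC(C)(O)C12[CH]3[Co]1(=C=O)(=C=O)(=C=O)[Co]23(=C=O)(=C=O)=C=O | intermediate
5 | hexacarbonyldicobalt complex of 2-methyl-5-(2-methylbut-3-yn-2-yl)cyclopent-2-en-1-one (racemic) | CC1=CCC(C1=O)C(C)(C)C23[CH]4[Co]2(=C=O)(=C=O)(=C=O)[Co]34(=C=O)(=C=O)=C=O | intermediate
6 | 2-methyl-5-(2-methylbut-3-yn-2-yl)cyclopent-2-en-1-one (racemic) | CC1=CCC(C1=O)C(C)(C)C#C | intermediate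
7 | ethyl 2-(hydroxymethyl)prop-2-enoate | C=C(CO)C(=O)OCC | starting material
8 | ethyl 2-({[tert-butyl(dimethyl)silyl]oxy}methyl)prop-2-enoate | C=C(CO[Si](C)(C)C(C)(C)C)C(=O)OCC | intermediate
9 | ethyl 2,3-dibromo-2-({[tert-butyl(dimethyl)silyl]oxy}methyl)propanoate (racemic) | BrCC(Br)(CO[Si](C)(C)C(C)(C)C)C(=O)OCC | intermediate
10 | ethyl (E)-3-bromo-2-({[tert-butyl(dimethyl)silyl]oxy}methyl)prop-2-enoate (Br trans to ester) | CCOC(=O)/C(=C/Br)CO[Si](C)(C)C(C)(C)C | intermediate
11 | (Z)-3-bromo-2-({[tert-butyl(dimethyl)silyl]oxy}methyl)prop-2-en-1-ol (Br trans to CH2OH) | OC/C(=C/Br)CO[Si](C)(C)C(C)(C)C | intermediate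
12 | (E)-{[3-bromo-2-(bromomethyl)prop-2-en-1-yl]oxy}(tert-butyl)dimethylsilane (vinyl Br trans to CH2Br) | BrC/C(=C/Br)CO[Si](C)(C)C(C)(C)C | intermediate
13 | 5-[(6Z)-7-bromo-6-({[tert-butyl(dimethyl)silyl]oxy}methyl)-2-methylhept-6-en-3-yn-2-yl]-2-methylcyclopent-2-en-1-one | CC1=CCC(C1=O)C(C)(C)C#CC/C(=C/Br)CO[Si](C)(C)C(C)(C)C | intermediate
14 | 5-[(3Z,6Z)-7-bromo-6-({[tert-butyl(dimethyl)silyl]oxy}methyl)-2-methylhepta-3,6-dien-2-yl]-2-methylcyclopent-2-en-1-one | CC1=CCC(C1=O)C(C)(C)/C=C\C/C(=C/Br)CO[Si](C)(C)C(C)(C)C | intermediate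
15 | 5-[(3Z,6Z)-7-bromo-6-(hydroxymethyl)-2-methylhepta-3,6-dien-2-yl]-2-methylcyclopent-2-en-1-one | CC1=CCC(C1=O)C(C)(C)/C=C\C/C(=C/Br)CO | intermediate
16 | (2Z,4Z)-2-(bromomethylidene)-6-methyl-6-(3-methyl-2-oxocyclopent-3-en-1-yl)hept-4-enal | O=C/C(=C\Br)C/C=C\C(C)(C)C1CC=C(C)C1=O | intermediate
17 | (2Z,4Z)-2-(bromomethylidene)-6-{2-[tert-butyl(dimethyl)silyl]oxy-3-methylcyclopenta-1,3-dien-1-yl}-6-methylhept-4-enal | O=C/C(=C\Br)C/C=C\C(C)(C)C1=C(O[Si](C)(C)C(C)(C)C)C(C)=CC1 | intermediate
18 | exo-formyl exo-bromo norbornene silyl enol ether (Diels–Alder adduct) | O=C[C@]12CC=CC(C)(C)[C@]13C[C@@H](C(C)=C3O[Si](C)(C)C(C)(C)C)[C@@H]2Br | intermediate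
19 | caesium enolate of the adduct (Ck–O⁻, Ck=Cj) | O=C[C@]12CC=CC(C)(C)[C@]13C[C@@H](C(C)=C3[O-])[C@@H]2Br.[Cs+] | intermediate
20 | tricyclene keto aldehyde | O=C[C@]12CC=CC(C)(C)[C@]13C[C@@H]1[C@H]2[C@]1(C)C3=O | intermediate
21 | tricyclene diol (Ca–CH2OH, Ck–OH toward Cg) | OC[C@]12CC=CC(C)(C)[C@]13C[C@@H]1[C@H]2[C@]1(C)[C@H]3O | intermediate
22 | Cc,Cd-osmate(VI) ester of 21, dioxo, TMEDA-chelated | OC[C@]12C[C@H](O4)[C@H](O[Os-2]45(=O)(=O)[N+](C)(C)CC[N+]5(C)C)C(C)(C)[C@]13C[C@@H]1[C@H]2[C@]1(C)[C@H]3O | intermediate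
23 | tetraol | OC[C@]12C[C@H](O)[C@H](O)C(C)(C)[C@]13C[C@@H]1[C@H]2[C@]1(C)[C@H]3O | intermediate
24 | CNP0111873.1 | CC(=O)OC[C@]12C[C@H](O)[C@H](OC(C)=O)C(C)(C)[C@]13C[C@@H]1[C@H]2[C@]1(C)[C@H]3OC(C)=O | target

**Step count**

Total: 17 steps. Longest linear sequence: 14 steps (7 → 24, steps 4–17).

**Steps most likely to fail**

1. Step 13. Face and exo/endo control may be lost. The silyloxy group polarises the diene against the tether-imposed regiochemistry, so the cycloaddition is not accelerated by it. The tether must sit endo, where the forming cyclohexene is more twisted. An uncatalysed background cycloaddition, protodesilylation of the diene, or Mukaiyama-type attack of Cf on the activated enal could then compete. Fallback (catalyst control replaced by resolution, no Lewis acid): 17 is cyclised thermally (toluene, BHT, 40–60 °C) to the racemic adduct F1. CsF/DMF then gives the racemic keto aldehyde F2, and Al(Oi-Pr)3/i-PrOH gives the racemic diol F3. The primary alcohol is esterified with (R)-2-methoxy-2-phenylacetic acid (EDC, DMAP, 0 °C) to the diastereomeric esters, the (R)-O-methylmandelate of 21 F4 and the (R)-O-methylmandelate of ent-21 F5, which are separated by chromatography. K2CO3/MeOH on F4 returns 21, and the route resumes at step 16.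

2. Step 15. Hydride transfer to the ketone flanked by two quaternary carbons may be too slow for equilibration, leaving the kinetically formed Ck epimer or unreduced ketone. Fallback (irreversible reduction, then a separate redox-neutral epimerisation): 20 is reduced with LiAlH4 (THF, 0 °C) under steric approach control to the Ck-epimeric diol F6 (OH toward Ca). Its secondary carbinol is then equilibrated by ruthenium-catalysed hydrogen transfer (chlorodicarbonyl(pentaphenylcyclopentadienyl)ruthenium, KOt-Bu, toluene, 60 °C) to 21, where the route resumes at step 16.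

3. Step 16. The bishomoallylic hydroxyl may direct too weakly, so that osmium adds to the face of Cc=Cd away from CH2OH, or the hindered alkene may react sluggishly. Fallback (oxygen delivered to the face opposite to the attacking electrophile): 21 is acetylated (Ac2O, DMAP, Et3N) to the diacetate F7. I2/AgOAc in AcOH gives the trans-iodo acetate F8 (I on Cd, OAc on Cc). Wet AcOH/AgOAc at 90 °C converts it through the acetoxonium ion into the cis-hydroxy acetate F9 (Woodward cis-hydroxylation). LiAlH4 removes all acetates to give 23, and the route resumes at step 17.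

**Further compounds**

F1 | step 13 | racemic Diels–Alder adduct (18 and its enantiomer) | O=C[C@]12CC=CC(C)(C)[C@]13C[C@@H](C(C)=C3O[Si](C)(C)C(C)(C)C)[C@@H]2Br.O=C[C@@]12CC=CC(C)(C)[C@@]13C[C@H](C(C)=C3O[Si](C)(C)C(C)(C)C)[C@H]2Br
F2 | step 13 | racemic tricyclene keto aldehyde (20 and its enantiomer) | O=C[C@]12CC=CC(C)(C)[C@]13C[C@@H]1[C@H]2[C@]1(C)C3=O.O=C[C@@]12CC=CC(C)(C)[C@@]13C[C@H]1[C@@H]2[C@@]1(C)C3=O
F3 | step 13 | racemic tricyclene diol (21 and its enantiomer) | OC[C@]12CC=CC(C)(C)[C@]13C[C@@H]1[C@H]2[C@]1(C)[C@H]3O.OC[C@@]12CC=CC(C)(C)[C@@]13C[C@H]1[C@@H]2[C@@]1(C)[C@@H]3O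
F4 | step 13 | (R)-O-methylmandelate of 21 (primary ester) | CO[C@@H](C(=O)OC[C@]12CC=CC(C)(C)[C@]13C[C@@H]1[C@H]2[C@]1(C)[C@H]3O)c1ccccc1
F5 | step 13 | (R)-O-methylmandelate of ent-21 (primary ester) | CO[C@@H](C(=O)OC[C@@]12CC=CC(C)(C)[C@@]13C[C@H]1[C@@H]2[C@@]1(C)[C@@H]3O)c1ccccc1
F6 | step 15 | Ck-epimeric diol (Ck–OH toward Ca) | OC[C@]12CC=CC(C)(C)[C@]13C[C@@H]1[C@H]2[C@]1(C)[C@@H]3O
F7 | step 16 | diacetate of 21 (CH2OAc, Ck–OAc) | CC(=O)OC[C@]12CC=CC(C)(C)[C@]13C[C@@H]1[C@H]2[C@]1(C)[C@H]3OC(C)=O
F8 | step 16 | trans-iodo acetate (Cc–OAc on the CH2OAc face, Cd–I on the opposite face) | CC(=O)OC[C@]12C[C@H](OC(C)=O)[C@@H](I)C(C)(C)[C@]13C[C@@H]1[C@H]2[C@]1(C)[C@H]3OC(C)=O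
F9 | step 16 | cis-hydroxy acetate (Cc–OAc, Cd–OH, both on the CH2OAc face) | CC(=O)OC[C@]12C[C@H](OC(C)=O)[C@H](O)C(C)(C)[C@]13C[C@@H]1[C@H]2[C@]1(C)[C@H]3OC(C)=O
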